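**Retrosynthetic overview**
1. Target 16 comes from 15 by removal of three O‑benzyl groups. 15 comes from coumarin 13 by an enantioselective copper hydride 1,4‑reduction, which sets C4.
2. 13 comes from the open‑chain aryl β‑iodocinnamate 12 by one radical cascade that makes both C4–C4a and O1–C8a. The ester oxygen starts on C4a, C4 takes its place by ipso attack, and the carboxyl group moves to C8a.
3. Enabling feature: in ring A, C4a lies between oxygen‑bearing C5 (blocked) and C8a–H, and C8a is next to the acyl‑bearing C8. A 1,2,4‑trioxygenated aryl ester can therefore only rearrange to the 1,3,5‑pattern with the lactone oxygen beside the ketone.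
4. 12 comes from phenol 6 (made from 4‑bromoresorcinol 1 and acid 2) and iodo acid 11 (made from alkyne 7, CO2 and HI).
5. Ring order: ring A and the three phenyl rings are bought. Ring B is the only ring built, in step 7, through a transient five‑membered spiro ring.

Key step: step 7

Remark on numbering: locants O1, C2 … C8a follow the chromen‑2‑one numbering of the target. Ring A is the benzo ring and ring B is the lactone ring.
Assumption: the facial sense of the copper hydride step is assigned by analogy with simpler 4‑arylcoumarins. If a first run shows 4R, the enantiomeric ligand is used.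

**Step 1**
Reactants: 1 4‑bromoresorcinol (4‑bromobenzene‑1,3‑diol); 2 3‑phenylpropanoic acid
Product: 3 1‑(5‑bromo‑2,4‑dihydroxyphenyl)‑3‑phenylpropan‑1‑one
Conditions: BF3·OEt2 (promoter and solvent), 85 °C; then water
Reagents that add atoms: none
Why: Friedel–Crafts (Nencki‑type) acylation of a resorcinol with a free acid should go to the one unhindered position that is ortho to one OH and para to the other, which puts Br on the future C4a and the ketone on the future C8.

**Step 2**
Reactants: 3 1‑(5‑bromo‑2,4‑dihydroxyphenyl)‑3‑phenylpropan‑1‑one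
Product: 4 1‑[2,4‑bis(benzyloxy)‑5‑bromophenyl]‑3‑phenylpropan‑1‑one
Conditions: BnBr (2.4 equiv), K2CO3, DMF, 70 °C
Reagents that add atoms: benzyl bromide, BrCc1ccccc1
Why: Williamson ether synthesis at 70 °C should alkylate both phenols, including the hydrogen‑bonded one, and gives ethers that survive the radical step and leave under neutral conditions at the end.

**Step 3**
Reactants: 4 1‑[2,4‑bis(benzyloxy)‑5‑bromophenyl]‑3‑phenylpropan‑1‑one
Product: 6 1‑[2,4‑bis(benzyloxy)‑5‑hydroxyphenyl]‑3‑phenylpropan‑1‑one, via pinacol boronate 5 (not isolated)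
Conditions: B2pin2, Pd(dppf)Cl2 (3 mol %), KOAc, 1,4‑dioxane, 90 °C; then 30 % H2O2, cat. NaOH, THF/H2O, 0 °C to rt
Reagents that add atoms: bis(pinacolato)diboron, CC1(C)OB(OC1(C)C)B1OC(C)(C)C(C)(C)O1; hydrogen peroxide, OO
Why: Miyaura borylation through zerovalent palladium followed by ipso oxidation of the C–B bond is a standard bromide‑to‑phenol exchange, and it should be much faster than any peroxide attack on the hindered ketone.

**Step 4**
Reactants: 7 1‑(benzyloxy)‑4‑ethynylbenzene
Product: 10 3‑[4‑(benzyloxy)phenyl]prop‑2‑ynoic acid, via lithium acetylide 8 (not isolated), via lithium carboxylate 9 (not isolated)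
Conditions: n‑BuLi, THF, −78 °C; CO2 (gas), −78 °C to rt; 1 M HCl
Reagents that add atoms: carbon dioxide, O=C=O; n‑butyllithium, [Li]CCCC (lithium stays only in 8 and 9)
Why: Deprotonation of a terminal alkyne and carboxylation of the acetylide is a standard route to arylpropiolic acids, and the benzyl ether is inert to it.

**Step 5**
Reactants: 10 3‑[4‑(benzyloxy)phenyl]prop‑2‑ynoic acid
Product: 11 (2Z)‑3‑[4‑(benzyloxy)phenyl]‑3‑iodoprop‑2‑enoic acid
Conditions: NaI (1.6 equiv), AcOH, 110 °C
Reagents that add atoms: sodium iodide, [Na+].[I-]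
Why: Hydroiodination of a 2‑alkynoic acid derivative (anti conjugate addition of HI made in the flask) puts iodine on the aryl‑bearing β‑carbon, both conjugate and cation‑type polarisation agree on this regiochemistry, and the alkene geometry does not matter later.

**Step 6**
Reactants: 6 1‑[2,4‑bis(benzyloxy)‑5‑hydroxyphenyl]‑3‑phenylpropan‑1‑one; 11 (2Z)‑3‑[4‑(benzyloxy)phenyl]‑3‑iodoprop‑2‑enoic acid
Product: 12 2,4‑bis(benzyloxy)‑5‑(3‑phenylpropanoyl)phenyl (2Z)‑3‑[4‑(benzyloxy)phenyl]‑3‑iodoprop‑2‑enoate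
Conditions: DCC, DMAP (10 mol %), CH2Cl2, 0 °C to rt
Reagents that add atoms: none
Why: Steglich esterification joins the only free phenol to the acid under mild conditions and places the ester oxygen on the carbon that becomes C4a.

**Step 7**
Reactants: 12 2,4‑bis(benzyloxy)‑5‑(3‑phenylpropanoyl)phenyl (2Z)‑3‑[4‑(benzyloxy)phenyl]‑3‑iodoprop‑2‑enoate
Product: 13 5,7‑bis(benzyloxy)‑4‑[4‑(benzyloxy)phenyl]‑8‑(3‑phenylpropanoyl)‑2H‑chromen‑2‑one
Conditions: fac‑Ir(ppy)3 (2 mol %), K2HPO4 (2 equiv), degassed MeCN (0.02 M), blue LEDs (450 nm), rt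
Reagents that add atoms: none
Why: Proposed new method: the excited photocatalyst, which is known to reduce alkenyl iodides, gives one electron to the C–I bond of 12, iodide leaves and a linear α‑aryl vinyl radical at C4 results, the same kind of radical that forms when radicals add to aryl 3‑arylpropiolates in the known radical addition / ipso‑cyclisation / 1,2‑ester‑migration route to 3‑substituted coumarins (the closest known reaction type); only the way the radical is made, which leaves H on C3, is new. The radical closes 5‑exo‑trig on the ipso carbon C4a (C4–C4a bond), the spiro cyclohexadienyl radical regains aromaticity by scission of the old C4a–O bond, and the resulting alkenoyloxy radical, held cis to ring A, adds 6‑endo‑trig to C8a (O1–C8a bond) and closes ring B. The new cyclohexadienyl radical, stabilised by the C8 acyl group and the C4 styrene unit, is oxidised by the oxidised photocatalyst (tetravalent iridium) and loses its proton to K2HPO4, so the step is redox‑neutral. Site selectivity comes from the substrate: C5 carries OBn and no H, so addition there can only revert and C8a alone can end the sequence, while direct 6‑endo attack of the vinyl radical on C8a is slower than ipso closure and is hindered by the neighbouring acyl group. No stoichiometric oxidant is present, so the spiro radical should fragment rather than be oxidised with loss of a benzyl group. No stereocentre is formed in this step.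

**Step 8**
Reactants: 13 5,7‑bis(benzyloxy)‑4‑[4‑(benzyloxy)phenyl]‑8‑(3‑phenylpropanoyl)‑2H‑chromen‑2‑one
Product: 15 (4S)‑5,7‑bis(benzyloxy)‑4‑[4‑(benzyloxy)phenyl]‑8‑(3‑phenylpropanoyl)‑3,4‑dihydro‑2H‑chromen‑2‑one, via boron enolate 14 (not isolated)
Conditions: CuCl (5 mol %), NaOtBu (5 mol %), (S)‑DTBM‑SEGPHOS (5.5 mol %), HBpin (1.5 equiv), toluene, 0 °C to rt; then sat. aq. NH4Cl
Reagents that add atoms: pinacolborane, CC1(C)OBOC1(C)C (its boron group stays only in 14)
Why: Copper hydride catalysed enantioselective 1,4‑hydroboration (conjugate reduction), a reaction type established on 4‑arylcoumarins, should deliver hydride from the ligand‑bound monovalent copper hydride to one face of the planar, geometrically fixed C3=C4 bond so that the bulky bisphosphine alone sets C4 as S, the boron enolate 14 blocks over‑reduction of the lactone, and the C8 ketone, twisted between two ortho oxygen substituents, should react more slowly.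

**Step 9**
Reactants: 15 (4S)‑5,7‑bis(benzyloxy)‑4‑[4‑(benzyloxy)phenyl]‑8‑(3‑phenylpropanoyl)‑3,4‑dihydro‑2H‑chromen‑2‑one
Product: 16 (4S)‑5,7‑dihydroxy‑4‑(4‑hydroxyphenyl)‑8‑(3‑phenylpropanoyl)‑3,4‑dihydro‑2H‑chromen‑2‑one (CNP0383109.1)
Conditions: H2 (1 atm), 10 % Pd/C, EtOAc, rt
Reagents that add atoms: none
Why: Heterogeneous hydrogenolysis cleaves the three O–benzyl bonds under neutral aprotic conditions that neither open the lactone (so it cannot move to the freed C5–OH) nor touch the C4–H stereocentre, and electron‑rich, hydrogen‑bonded aryl ketones of this kind normally survive such debenzylations.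

**Compound list**
1 | 4‑bromoresorcinol | Oc1ccc(Br)c(O)c1 | starting material
2 | 3‑phenylpropanoic acid | OC(=O)CCc1ccccc1 | starting material
3 | 1‑(5‑bromo‑2,4‑dihydroxyphenyl)‑3‑phenylpropan‑1‑one | O=C(CCc1ccccc1)c1cc(Br)c(O)cc1O | intermediate
4 | 1‑[2,4‑bis(benzyloxy)‑5‑bromophenyl]‑3‑phenylpropan‑1‑one | O=C(CCc1ccccc1)c1cc(Br)c(OCc2ccccc2)cc1OCc1ccccc1 | intermediate
5 | 1‑[2,4‑bis(benzyloxy)‑5‑(4,4,5,5‑tetramethyl‑1,3,2‑dioxaborolan‑2‑yl)phenyl]‑3‑phenylpropan‑1‑one | O=C(CCc1ccccc1)c1cc(B2OC(C)(C)C(C)(C)O2)c(OCc2ccccc2)cc1OCc1ccccc1 | intermediate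
6 | 1‑[2,4‑bis(benzyloxy)‑5‑hydroxyphenyl]‑3‑phenylpropan‑1‑one | O=C(CCc1ccccc1)c1cc(O)c(OCc2ccccc2)cc1OCc1ccccc1 | intermediate
7 | 1‑(benzyloxy)‑4‑ethynylbenzene | C#Cc1ccc(OCc2ccccc2)cc1 | starting material
8 | lithium [4‑(benzyloxy)phenyl]acetylide | [Li]C#Cc1ccc(OCc2ccccc2)cc1 | intermediate
9 | lithium 3‑[4‑(benzyloxy)phenyl]prop‑2‑ynoate | [Li+].[O-]C(=O)C#Cc1ccc(OCc2ccccc2)cc1 | intermediate
10 | 3‑[4‑(benzyloxy)phenyl]prop‑2‑ynoic acid | OC(=O)C#Cc1ccc(OCc2ccccc2)cc1 | intermediate
11 | (2Z)‑3‑[4‑(benzyloxy)phenyl]‑3‑iodoprop‑2‑enoic acid | OC(=O)/C=C(\I)c1ccc(OCc2ccccc2)cc1 | intermediate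
12 | 2,4‑bis(benzyloxy)‑5‑(3‑phenylpropanoyl)phenyl (2Z)‑3‑[4‑(benzyloxy)phenyl]‑3‑iodoprop‑2‑enoate | O=C(/C=C(\I)c1ccc(OCc2ccccc2)cc1)Oc1cc(C(=O)CCc2ccccc2)c(OCc2ccccc2)cc1OCc1ccccc1 | intermediate
13 | 5,7‑bis(benzyloxy)‑4‑[4‑(benzyloxy)phenyl]‑8‑(3‑phenylpropanoyl)‑2H‑chromen‑2‑one | O=C1C=C(c2ccc(OCc3ccccc3)cc2)c2c(OCc3ccccc3)cc(OCc3ccccc3)c(C(=O)CCc3ccccc3)c2O1 | intermediate
14 | (4S)‑2‑(pinacolboryloxy)‑4H‑chromene boron enolate of 15 | CC1(C)OB(OC2=C[C@@H](c3ccc(OCc4ccccc4)cc3)c3c(OCc4ccccc4)cc(OCc4ccccc4)c(C(=O)CCc4ccccc4)c3O2)OC1(C)C | intermediate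
15 | (4S)‑5,7‑bis(benzyloxy)‑4‑[4‑(benzyloxy)phenyl]‑8‑(3‑phenylpropanoyl)‑3,4‑dihydro‑2H‑chromen‑2‑one | O=C1C[C@@H](c2ccc(OCc3ccccc3)cc2)c2c(OCc3ccccc3)cc(OCc3ccccc3)c(C(=O)CCc3ccccc3)c2O1 | intermediate
16 | (4S)‑5,7‑dihydroxy‑4‑(4‑hydroxyphenyl)‑8‑(3‑phenylpropanoyl)‑3,4‑dihydro‑2H‑chromen‑2‑one | O=C1C[C@@H](c2ccc(O)cc2)c2c(O)cc(O)c(C(=O)CCc3ccccc3)c2O1 | target

**Step count**
Total steps: 9. Longest linear sequence: 7 (steps 1, 2, 3, 6, 7, 8, 9).

**Steps most likely to fail**

Step 7 (labelled new).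
- What may go wrong: the vinyl radical may abstract hydrogen before it cyclises, it may close directly on C8a, or the spiro radical may be oxidised with loss of a benzyl group.
- Fallback (known chemistry): it sets out from 6 and 10.
- Steglich esterification gives 2,4‑bis(benzyloxy)‑5‑(3‑phenylpropanoyl)phenyl 3‑[4‑(benzyloxy)phenyl]prop‑2‑ynoate F1.
- The established sulfonyl‑radical addition / ipso‑cyclisation / ester‑migration cascade of aryl 3‑arylpropiolates (p‑toluenesulfinic acid, eosin Y, t‑BuOOH, visible light) forms the same two bonds. It gives 5,7‑bis(benzyloxy)‑4‑[4‑(benzyloxy)phenyl]‑3‑(4‑methylbenzenesulfonyl)‑8‑(3‑phenylpropanoyl)‑2H‑chromen‑2‑one F2.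
- Copper hydride catalysed enantioselective conjugate reduction, known for β,β‑disubstituted vinyl sulfones and for coumarins, gives the (4S)‑3‑(4‑methylbenzenesulfonyl)‑3,4‑dihydro compound F3 as C3 epimers.
- Aluminium amalgam in wet THF removes the sulfonyl group, and the route is rejoined at 15.

Step 8.
- What may go wrong: hydride delivery may be slow or poorly face‑selective at the crowded C4 beside the 5‑benzyloxy group, and 1,2‑reduction of the C8 ketone may compete.
- Fallback: the aryl group, not hydrogen, is brought in at the stereo‑defining event. It sets out from 6.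
- Steglich esterification with bought (Z)‑3‑iodoacrylic acid gives 2,4‑bis(benzyloxy)‑5‑(3‑phenylpropanoyl)phenyl (2Z)‑3‑iodoprop‑2‑enoate F4.
- The cascade of step 7 gives 5,7‑bis(benzyloxy)‑8‑(3‑phenylpropanoyl)‑2H‑chromen‑2‑one F5.
- Rhodium‑catalysed asymmetric 1,4‑addition (Hayashi–Miyaura type, established on coumarins) of 4‑(benzyloxy)phenylboronic acid with Rh(acac)(C2H4)2 and SEGPHOS in dioxane/water at 60 °C sets C4. The route is rejoined at 15.

Step 1.
- What may go wrong: bromine may be lost or may migrate on the very electron‑rich ring in hot Lewis acid, and positional control of the acylation would then erode.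
- Fallback: the halogen is introduced after acylation. It sets out from 2.
- BF3·OEt2 acylation of bought resorcinol gives 1‑(2,4‑dihydroxyphenyl)‑3‑phenylpropan‑1‑one F6.
- Benzylation (BnBr, K2CO3, DMF) gives 1‑[2,4‑bis(benzyloxy)phenyl]‑3‑phenylpropan‑1‑one F7.
- NBS in MeCN at 0 °C brominates the only open position that is para to one ether and ortho to the other. The route is rejoined at 4.

**Further compounds**
F1 | step 7 | 2,4‑bis(benzyloxy)‑5‑(3‑phenylpropanoyl)phenyl 3‑[4‑(benzyloxy)phenyl]prop‑2‑ynoate | O=C(C#Cc1ccc(OCc2ccccc2)cc1)Oc1cc(C(=O)CCc2ccccc2)c(OCc2ccccc2)cc1OCc1ccccc1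
F2 | step 7 | 5,7‑bis(benzyloxy)‑4‑[4‑(benzyloxy)phenyl]‑3‑(4‑methylbenzenesulfonyl)‑8‑(3‑phenylpropanoyl)‑2H‑chromen‑2‑one | O=C1C(S(=O)(=O)c2ccc(C)cc2)=C(c2ccc(OCc3ccccc3)cc2)c2c(OCc3ccccc3)cc(OCc3ccccc3)c(C(=O)CCc3ccccc3)c2O1
F3 | step 7 | (4S)‑5,7‑bis(benzyloxy)‑4‑[4‑(benzyloxy)phenyl]‑3‑(4‑methylbenzenesulfonyl)‑8‑(3‑phenylpropanoyl)‑3,4‑dihydro‑2H‑chromen‑2‑one (C3 epimers) | O=C1C(S(=O)(=O)c2ccc(C)cc2)[C@@H](c2ccc(OCc3ccccc3)cc2)c2c(OCc3ccccc3)cc(OCc3ccccc3)c(C(=O)CCc3ccccc3)c2O1
F4 | step 8 | 2,4‑bis(benzyloxy)‑5‑(3‑phenylpropanoyl)phenyl (2Z)‑3‑iodoprop‑2‑enoate | O=C(/C=C\I)Oc1cc(C(=O)CCc2ccccc2)c(OCc2ccccc2)cc1OCc1ccccc1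
F5 | step 8 | 5,7‑bis(benzyloxy)‑8‑(3‑phenylpropanoyl)‑2H‑chromen‑2‑one | O=C1C=Cc2c(OCc3ccccc3)cc(OCc3ccccc3)c(C(=O)CCc3ccccc3)c2O1
F6 | step 1 | 1‑(2,4‑dihydroxyphenyl)‑3‑phenylpropan‑1‑one | O=C(CCc1ccccc1)c1ccc(O)cc1O
F7 | step 1 | 1‑[2,4‑bis(benzyloxy)phenyl]‑3‑phenylpropan‑1‑one | O=C(CCc1ccccc1)c1ccc(OCc2ccccc2)cc1OCc1ccccc1
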